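**Retrosynthetic overview**
1. The target comes from its tetra-silyl ether. The C2–aryl bond is cut back to a lactol acetate plus an arylzinc reagent, and axial attack sets C2.
2. The lactol acetate comes from the 3,5-cis δ-lactone. C3 is set by C-protonation of the lactone's ketene silyl acetal.
3. The δ-lactone comes from a two-atom ring expansion of a 3-substituted oxetane with an ester enolate. This step makes the C3–C4 bond and sets C5.
4. The oxetanyl carbinol comes from oxetane-3-carbaldehyde by catalytic asymmetric arylation, the only external source of chirality. The ester comes from a Heck arylation of methyl pent-4-enoate.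
5. Only one ring is built: the bought four-membered ring becomes the oxane ring in step 3. All three aryl rings come from one protected 4-bromophenol.

**Assumption:** the SMILES is read as (2R,3S,5R) in the oxane ring and (R) at the carbinol carbon, so all three ring substituents lie on one face; 1 is bought as the silyl ether, and if the ligand in step 2 induces the opposite sense, its other enantiomer is used.

Ar = 4-(tert-butyldimethylsilyloxy)phenyl throughout. Positions C2–C6 follow the oxane numbering of the target.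

Step 1
Reactants: 1 (4-bromophenoxy)(tert-butyl)dimethylsilane; 2 methyl pent-4-enoate
Product: 3 methyl (4E)-5-Ar-pent-4-enoate
Conditions: Pd(OAc)2 (2 mol %), P(o-tol)3, Et3N, DMF, 100 °C
Reagents that add atoms: none
Why: Mizoroki–Heck arylation, in which carbopalladation at the terminal carbon and syn β-hydride elimination toward the benzylic hydrogen give the conjugated E-styrene, and no stereocentre is formed.

Step 2
Reactants: 1 (4-bromophenoxy)(tert-butyl)dimethylsilane; 4 oxetane-3-carbaldehyde
Product: 8 (R)-Ar(oxetan-3-yl)methanol, via aryllithium 5 (not isolated), via arylzinc chloride 6 (not isolated), via aryl(butyl)zinc 7 (not isolated)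
Conditions: n-BuLi, t-BuOMe, −78 °C; ZnCl2, 0 °C; n-BuLi, 0 °C; Et2NCH2CH2NEt2, (−)-3-exo-morpholinoisoborneol (5 mol %), toluene; then 4, 0 °C
Reagents that add atoms: none
Why: Catalytic enantioselective aryl transfer from a mixed aryl(alkyl)zinc to an α-branched aliphatic aldehyde under amino-alcohol ligand control, in which the achiral aldehyde sees only reagent control, the diamine masks LiCl to suppress the racemic background, and the R carbinol centre is set.

Step 3
Reactants: 8 (R)-Ar(oxetan-3-yl)methanol; 3 methyl (4E)-5-Ar-pent-4-enoate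
Product: 13 (5R)-5-[(R)-hydroxy(Ar)methyl]-3-[(E)-3-Ar-prop-2-en-1-yl]oxan-2-one (C3 epimer mixture), via aluminium alkoxide chelate 9 (not isolated), via lithium enolate 10 (not isolated), via diethylaluminium enolate 11 (not isolated), via ring-opened hydroxy ester 12 (not isolated)
Conditions: 8, Me3Al (1.0 equiv), toluene, 0 °C; separately 3 (2.2 equiv), LiN(i-Pr)2, THF–toluene, −78 °C, then Et2AlCl; combine, −40 to 23 °C; aq potassium sodium tartrate
Reagents that add atoms: none
Why: Proposed new method: a hydroxyl-directed, desymmetrising two-atom ring expansion of a 3-substituted oxetane, in which the dimethylaluminium alkoxide binds the oxetane oxygen intramolecularly in a pinane-like bicyclo[3.1.1] chelate that activates the ring and holds the aryl group of the R carbinol over the backside trajectory of one CH2, so the aluminium ester enolate opens the other CH2 by SN2 (new C3–C4 bond, C5 fixed as R), and the freed primary alkoxide then acylates on the methyl ester to close the six-membered lactone in preference to the hindered benzylic oxygen; the closest known reaction types are the Lewis-acid-promoted opening of oxetanes by lithium ester enolates to δ-lactones, the opening of epoxides by diethylaluminium ester enolates and the alkoxide-directed opening of 2,3-epoxy alcohols, none of which has been used to tell apart the two CH2 groups of an oxetane with a carbon nucleophile.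

Step 4
Reactants: 13 hydroxy lactone (C3 epimer mixture)
Product: 15 (3S,5R)-5-[(R)-(tert-butyldimethylsilyloxy)(Ar)methyl]-3-[(E)-3-Ar-prop-2-en-1-yl]oxan-2-one, via bis-silylated ketene acetal 14 (not isolated)
Conditions: t-BuMe2SiOTf (3 equiv), Et3N, CH2Cl2, 0 to 23 °C; then AcOH, THF–H2O, 0 °C
Reagents that add atoms: tert-butyldimethylsilyl triflate CC(C)(C)[Si](C)(C)OS(=O)(=O)C(F)(F)F
Why: Silyl triflate O-silylation plus soft enolisation to the cyclic ketene silyl acetal erases C3, and kinetic C-protonation then comes axially on the face of the axial C5–H (chair-like transition state, C5 side chain equatorial), which places the cinnamyl group equatorial and cis to the C5 side chain (3S), also the more stable isomer.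

Step 5
Reactants: 15 silyl-protected cis-lactone
Product: 17 (3S,5R)-5-[(R)-(tert-butyldimethylsilyloxy)(Ar)methyl]-3-[(E)-3-Ar-prop-2-en-1-yl]oxan-2-yl acetate (anomer mixture), via aluminium lactolate 16 (not isolated)
Conditions: i-Bu2AlH, CH2Cl2, −78 °C; then pyridine, DMAP, Ac2O, −78 to −20 °C
Reagents that add atoms: acetic anhydride CC(=O)OC(C)=O
Why: Reductive acetylation of a lactone, in which the low-temperature aluminium lactolate is trapped in situ, so the ring never opens to the aldehyde, C3 is not epimerised, and the new anomeric centre is an inconsequential mixture.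

Step 6
Reactants: 17 lactol acetate; 1 (4-bromophenoxy)(tert-butyl)dimethylsilane
Product: 20 (2R,3S,5R)-2-Ar-5-[(R)-(tert-butyldimethylsilyloxy)(Ar)methyl]-3-[(E)-3-Ar-prop-2-en-1-yl]oxane, via arylmagnesium bromide 18 (not isolated), via diarylzinc 19 (not isolated)
Conditions: 1, Mg, THF; ZnBr2 (0.5 equiv per ArMgBr), Et2O, 0 °C; then 17, 0 to 23 °C
Reagents that add atoms: none
Why: SN1-type substitution of a lactol acetate by an arylzinc reagent (C-glycosylation type), in which the MgBr2 formed in the transmetalation ionises the acetate and the oxocarbenium ion, locked in the half-chair with the C3 and C5 groups pseudo-equatorial because the other half-chair has a syn-diaxial clash, is attacked axially through a chair-like transition state to give the axial 2-aryl group, that is 2,3-cis and 2,5-cis (2R).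

Step 7
Reactants: 20 tetra-silyl ether
Product: 21 4-[(2R,3S,5R)-5-[(R)-hydroxy(4-hydroxyphenyl)methyl]-3-[(E)-3-(4-hydroxyphenyl)prop-2-en-1-yl]oxan-2-yl]phenol
Conditions: n-Bu4NF, AcOH (1:1, 6 equiv), THF, 0 to 23 °C
Reagents that add atoms: none
Why: Fluoride-mediated desilylation, driven by the Si–F bond, removes all four silyl groups, and the AcOH buffer keeps phenoxide low so that the benzylic C2–O bond does not open to a quinone methide and no stereocentre is touched.

**Compound list**
1 | (4-bromophenoxy)(tert-butyl)dimethylsilane | CC(C)(C)[Si](C)(C)Oc1ccc(Br)cc1 | starting material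
2 | methyl pent-4-enoate | C=CCCC(=O)OC | starting material
3 | methyl (4E)-5-Ar-pent-4-enoate | COC(=O)CC/C=C/c1ccc(O[Si](C)(C)C(C)(C)C)cc1 | intermediate
4 | oxetane-3-carbaldehyde | O=CC1COC1 | starting material
5 | Ar-lithium | [Li]c1ccc(O[Si](C)(C)C(C)(C)C)cc1 | intermediate
6 | Ar-zinc chloride | Cl[Zn]c1ccc(O[Si](C)(C)C(C)(C)C)cc1 | intermediate
7 | butyl(Ar)zinc | CCCC[Zn]c1ccc(O[Si](C)(C)C(C)(C)C)cc1 | intermediate
8 | (R)-Ar(oxetan-3-yl)methanol | O1CC(C1)[C@@H](O)c1ccc(O[Si](C)(C)C(C)(C)C)cc1 | intermediate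
9 | dimethylaluminium alkoxide of 8 (Al also bound by the oxetane O) | O1CC(C1)[C@@H](O[Al](C)C)c1ccc(O[Si](C)(C)C(C)(C)C)cc1 | intermediate
10 | lithium enolate of 3 | [Li]OC(OC)=CC/C=C/c1ccc(O[Si](C)(C)C(C)(C)C)cc1 | intermediate
11 | diethylaluminium enolate of 3 | CC[Al](CC)OC(OC)=CC/C=C/c1ccc(O[Si](C)(C)C(C)(C)C)cc1 | intermediate
12 | methyl (4E)-2-[(2R,3R)-3-hydroxy-2-(hydroxymethyl)-3-Ar-propyl]-5-Ar-pent-4-enoate (C2 epimers; aluminium alkoxide in the flask, drawn as the diol) | COC(=O)C(C/C=C/c1ccc(O[Si](C)(C)C(C)(C)C)cc1)C[C@H](CO)[C@@H](O)c1ccc(O[Si](C)(C)C(C)(C)C)cc1 | intermediate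
13 | (5R)-5-[(R)-hydroxy(Ar)methyl]-3-[(E)-3-Ar-prop-2-en-1-yl]oxan-2-one (C3 epimers) | CC(C)(C)[Si](C)(C)Oc1ccc(/C=C/CC2C[C@@H]([C@@H](O)c3ccc(O[Si](C)(C)C(C)(C)C)cc3)COC2=O)cc1 | intermediate
14 | (3R)-6-(tert-butyldimethylsilyloxy)-3-[(R)-(tert-butyldimethylsilyloxy)(Ar)methyl]-5-[(E)-3-Ar-prop-2-en-1-yl]-3,4-dihydro-2H-pyran | CC(C)(C)[Si](C)(C)Oc1ccc(/C=C/CC=2C[C@@H]([C@@H](O[Si](C)(C)C(C)(C)C)c3ccc(O[Si](C)(C)C(C)(C)C)cc3)COC=2O[Si](C)(C)C(C)(C)C)cc1 | intermediate
15 | (3S,5R)-5-[(R)-(tert-butyldimethylsilyloxy)(Ar)methyl]-3-[(E)-3-Ar-prop-2-en-1-yl]oxan-2-one | CC(C)(C)[Si](C)(C)Oc1ccc(/C=C/C[C@H]2C[C@@H]([C@@H](O[Si](C)(C)C(C)(C)C)c3ccc(O[Si](C)(C)C(C)(C)C)cc3)COC2=O)cc1 | intermediate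
16 | diisobutylaluminium lactolate of 15 | CC(C)(C)[Si](C)(C)Oc1ccc(/C=C/C[C@H]2C[C@@H]([C@@H](O[Si](C)(C)C(C)(C)C)c3ccc(O[Si](C)(C)C(C)(C)C)cc3)COC2O[Al](CC(C)C)CC(C)C)cc1 | intermediate
17 | lactol acetate of 15 (anomers) | CC(C)(C)[Si](C)(C)Oc1ccc(/C=C/C[C@H]2C[C@@H]([C@@H](O[Si](C)(C)C(C)(C)C)c3ccc(O[Si](C)(C)C(C)(C)C)cc3)COC2OC(C)=O)cc1 | intermediate
18 | Ar-magnesium bromide | Br[Mg]c1ccc(O[Si](C)(C)C(C)(C)C)cc1 | intermediate
19 | di(Ar)zinc | CC(C)(C)[Si](C)(C)Oc1ccc([Zn]c2ccc(O[Si](C)(C)C(C)(C)C)cc2)cc1 | intermediate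
20 | tetra-silyl ether of the target, (2R,3S,5R), carbinol (R) | CC(C)(C)[Si](C)(C)Oc1ccc(/C=C/C[C@H]2C[C@@H]([C@@H](O[Si](C)(C)C(C)(C)C)c3ccc(O[Si](C)(C)C(C)(C)C)cc3)CO[C@H]2c2ccc(O[Si](C)(C)C(C)(C)C)cc2)cc1 | intermediate
21 | CNP0182155.1 | Oc1ccc(/C=C/C[C@H]2C[C@@H]([C@@H](O)c3ccc(O)cc3)CO[C@H]2c2ccc(O)cc2)cc1 | target

**Totals:** 7 steps in all; the longest linear sequence is 6 steps (steps 2 to 7, or steps 1 and 3 to 7).

**Steps most likely to fail**

Step 2. The aldehyde is fragile, and its ring oxygen may bind zinc and erode the ee. The fallback separates bond formation from stereocontrol. It sets out from 4 and 18 and comes back at 8. Grignard reagent 18 is added to 4 (THF, −78 °C) to give the racemic carbinol F1. Dess–Martin periodinane oxidises it to the aryl oxetanyl ketone F2. Corey–Bakshi–Shibata reduction ((S)-2-methyl-CBS-oxazaborolidine, BH3·SMe2), with aryl as the large group, then gives 8.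

Step 3 (the new reaction). The risks are too little activation by the tethered aluminium, low selectivity between the two CH2 groups, and lactonisation through the benzylic oxygen. The fallback uses known chemistry. It sets out from 8 and comes back at 15.
- 8 is silylated (t-BuMe2SiCl, imidazole, DMF) to the silyl ether F3.
- The oxetane is opened with Me3SiBr under a chiral squaramide hydrogen-bond-donor catalyst. This is a known enantioselective oxetane opening, used here under catalyst control, and it gives the bromide F4.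
- Lithium enolate 10 is alkylated with F4 (THF–DMPU) to the ester F5.
- Citric acid in MeOH removes the Me3Si group to give the hydroxy ester F6.
- F6 lactonises to 15 together with the C3 epimer F7.
- The mixture is converged on 15 through ketene acetal 14 exactly as in step 4.

Step 6. The basic arylzinc may eliminate the acetate to the glycal. The Lewis acids may ionise the benzylic silyl ether, or epimerise the axial aryl group to the equatorial one.

**Further compounds**
F1 | step 2 | rac-Ar(oxetan-3-yl)methanol | O1CC(C1)C(O)c1ccc(O[Si](C)(C)C(C)(C)C)cc1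
F2 | step 2 | Ar oxetan-3-yl ketone | O=C(C1COC1)c1ccc(O[Si](C)(C)C(C)(C)C)cc1
F3 | step 3 | tert-butyldimethylsilyl ether of 8 | O1CC(C1)[C@@H](O[Si](C)(C)C(C)(C)C)c1ccc(O[Si](C)(C)C(C)(C)C)cc1
F4 | step 3 | (1R,2R)-3-bromo-1-Ar-1-(tert-butyldimethylsilyloxy)-2-(trimethylsilyloxymethyl)propane | BrC[C@H](CO[Si](C)(C)C)[C@@H](O[Si](C)(C)C(C)(C)C)c1ccc(O[Si](C)(C)C(C)(C)C)cc1
F5 | step 3 | alkylated methyl ester (C2 epimers, O-SiMe3) | COC(=O)C(C/C=C/c1ccc(O[Si](C)(C)C(C)(C)C)cc1)C[C@H](CO[Si](C)(C)C)[C@@H](O[Si](C)(C)C(C)(C)C)c1ccc(O[Si](C)(C)C(C)(C)C)cc1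
F6 | step 3 | δ-hydroxy methyl ester (C2 epimers) | COC(=O)C(C/C=C/c1ccc(O[Si](C)(C)C(C)(C)C)cc1)C[C@H](CO)[C@@H](O[Si](C)(C)C(C)(C)C)c1ccc(O[Si](C)(C)C(C)(C)C)cc1
F7 | step 3 | (3R,5R) C3 epimer of 15 | CC(C)(C)[Si](C)(C)Oc1ccc(/C=C/C[C@@H]2C[C@@H]([C@@H](O[Si](C)(C)C(C)(C)C)c3ccc(O[Si](C)(C)C(C)(C)C)cc3)COC2=O)cc1
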